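The data come from a simulation for an exercise; noise was put on by code.

1. Start from the small charge: 1.90 mM of solid reagent against 2.0 mM of substrate, with the solid reagent undissolved at first.

| flask | substrate | solid reagent | initiator | remark | time |
|---|---|---|---|---|---|
| Sunday's | 2 mM | 1.9 mM | 25 µM | run made earlier |  |
| flask | 2.0 mM | 1.90 mM | 50 µM |  | 12 min |

Sunday's run (percent of the substrate charged)

| time / s | substrate / % | product / % |
|---|---|---|
| 10.0 | 100.9 | 0 |
| 12.0 | 99.8 | 0 |
| 20.0 | 99.2 | 2.2 |
| 30.0 | 97.0 | 3.0 |
| 50.0 | 93.2 | 6.4 |
| 80.0 | 83.8 | 16.8 |

(scatter of a reading: 1 percentage point)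

- given per volume of solution although it is solid: solid reagent
- the numbers in the tables scatter by 1 percentage point (one standard deviation)
- at the start none of the solid reagent is in solution
- the earlier runs do not show how much of partner is bound; that part of a forecast is a guess
- no earlier run changes the charge of initiator; that part of a forecast is a guess

* part of the substrate that has reacted at 12 min
* share of free partner in free partner and idle adduct together, at 12 min

2. Fold the charges into E = 0.950, the solid reagent charged per substrate charged.

3. Read E as a ceiling. In Sunday's run, product at 80.0 s stands at 16.8% with substrate at 83.8%, so the two move together. Assume one solid reagent per product; product then stops at 95.0% of the substrate charged, and solid reagent is the limiting reagent.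

4. Test whether E is enough: the flask must reach the ceiling in time. Take Sunday's last slope as a reading, 0.208 min⁻¹ of the charge. Held steady, it reaches E in 4.57 min, less than the 12 min allowed. So my reckoning puts c near 95.0%. The effect of doubling the initiator is a guess, and I reckon nothing for fr.

5. The forecast gives c = 94% and fr = 50%: “I expect it to sit close to that cap”.

6. The flask gives c = 96.6% and fr = 73.5%.

    initiator → 2 initiating radical (k = 5.30 × 10⁻⁴ s⁻¹)
    substrate + initiating radical → capped initiator + first chain carrier (k = 3.30 × 10⁶ L mol⁻¹ s⁻¹)
    partner + first chain carrier → product + second chain carrier (k = 2.50 × 10⁵ L mol⁻¹ s⁻¹)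
    substrate + second chain carrier → released group + first chain carrier (k = 1.20 × 10⁵ L mol⁻¹ s⁻¹)
    first chain carrier → ended carrier (k = 0.140 s⁻¹)
    2 first chain carrier → ended chains (k = 1.40 × 10⁶ L mol⁻¹ s⁻¹)
    partner + released group ⇌ idle adduct, settled at all times (K = 190 L mol⁻¹)
    solid reagent ⇌ partner, rate k8*(cs8 - [partner]) while solid is left; crystals form when [partner] > cs8 (solubility = 1.40 mM, k = 0.00710 s⁻¹)

7. Watch product: at 12.0 min it stands at 95.0%, against E of 95.0%, with solid reagent at 0% of its charge. Now take a neighbouring flask, the same but with 1.1 mM of solid reagent: E = 0.550, so expect product near 55.0%. That flask holds 55.0% of product at 12.0 min.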